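**Plan**

Numbering: the upper flavan-3-ol unit is unprimed (rings A, B, C), the lower flavan-3,4-diol unit is primed (rings D, E, F), and the two are joined C4–C6'.
Cuts, in retrosynthetic order: C4'–H (hydride onto a C4' ketone); the C3' and C4' oxygens (back to a C3'=C4' alkene); C3'=C4' (ring-closing metathesis); O1'–C2' (allylic etherification); C4–C6' (Friedel–Crafts arylation of a C4 cation by the future ring D). The upper unit is cut the same way at C3=C4 and O1–C2.
Enabling feature: in ring F the neighbouring carbons C3' and C4' both carry oxygen, and C4' is bound to ring D ortho to O1'. Ring F is therefore the metathesis product of a ring D styrene and an O1'-bound 1-arylallyl group, and C2' is the only stereocentre needed beforehand.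
Forward order: carbonate 4; ring C by etherification and metathesis (steps 4–6); C4 electrophile 11; C4–C6' bond to 2,4-dihydroxybenzaldehyde as ring D (step 9); benzylation, methylenation, etherification; ring F by metathesis (step 13); dihydroxylation, benzylic oxidation, debenzylation, hydride reduction.
Stereochemistry: C2 and C2' from the iridium phosphoramidite catalyst; C3 and C3' from OsO4 addition anti to the C2/C2' aryl; C4 from α-face arylation under control of the C3 acetate; C4' from axial hydride delivery to the 2',3'-trans dihydroflavonol.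

Key step: step 13

Assumption: the (Sa,Sc,Sc) antipode of the phosphoramidite ligand is taken to give the (S)-configured branched aryl ether from an (E)-cinnamyl carbonate; should a pilot run on 6 show the opposite sense, the (Ra,Rc,Rc) ligand is used in steps 5 and 12 and nothing else changes.

**Route**

Step 1
Reactants: 1 3,4-bis(benzyloxy)benzaldehyde
Product: 2 ethyl (2E)-3-[3,4-bis(benzyloxy)phenyl]prop-2-enoate
Conditions: Ph3P=CHCO2Et (1.2 equiv), toluene, 80 °C
Reagents that add atoms: ethyl (triphenylphosphoranylidene)acetate, CCOC(=O)C=P(c1ccccc1)(c1ccccc1)c1ccccc1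
Why: Wittig olefination with a stabilised ylide should give the (E)-cinnamate selectively and leaves the benzyl ethers alone.

Step 2
Reactants: 2 ethyl (2E)-3-[3,4-bis(benzyloxy)phenyl]prop-2-enoate
Product: 3 (2E)-3-[3,4-bis(benzyloxy)phenyl]prop-2-en-1-ol
Conditions: i-Bu2AlH (2.5 equiv), CH2Cl2, −78 °C; aq. KNaC4H4O6
Reagents that add atoms: none
Why: Hydride reduction of a conjugated ester with i-Bu2AlH proceeds 1,2 to the allylic alcohol without touching the alkene.

Step 3
Reactants: 3 (2E)-3-[3,4-bis(benzyloxy)phenyl]prop-2-en-1-ol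
Product: 4 (2E)-3-[3,4-bis(benzyloxy)phenyl]prop-2-en-1-yl methyl carbonate
Conditions: ClCO2Me, pyridine, CH2Cl2, 0 °C
Reagents that add atoms: methyl chloroformate, COC(=O)Cl
Why: Acylation of the primary allylic alcohol with a chloroformate gives the linear carbonate that serves as the leaving group for iridium allyl formation.

Step 4
Reactants: 5 4-(benzyloxy)-2-hydroxybenzaldehyde
Product: 6 5-(benzyloxy)-2-ethenylphenol
Conditions: Ph3PCH3Br (2.5 equiv), KOt-Bu (2.5 equiv), THF, 0 °C to rt; aq. NH4Cl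
Reagents that add atoms: methyltriphenylphosphonium bromide (CH2 source through its ylide), C[P+](c1ccccc1)(c1ccccc1)c1ccccc1.[Br-]
Why: Wittig methylenation with excess ylide converts a salicylaldehyde, present as its phenoxide, into the 2-vinylphenol.

Step 5
Reactants: 6 5-(benzyloxy)-2-ethenylphenol; 4 (2E)-3-[3,4-bis(benzyloxy)phenyl]prop-2-en-1-yl methyl carbonate
Product: 8 4-(benzyloxy)-2-{[(1S)-1-[3,4-bis(benzyloxy)phenyl]prop-2-en-1-yl]oxy}-1-ethenylbenzene, via lithium aryloxide 7 (not isolated)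
Conditions: 6 (1.3 equiv), LiN(SiMe3)2 (1.3 equiv), THF, 0 °C; then 4, [Ir(cod)Cl]2 (2 mol%), (Sa,Sc,Sc)-O,O'-(1,1'-binaphthalene-2,2'-diyl) N,N-bis(1-phenylethyl)phosphoramidite (4 mol%), THF, rt to 40 °C
Reagents that add atoms: none
Why: In this iridium-catalysed asymmetric allylic etherification the cyclometalated iridium phosphoramidite ionises the linear carbonate and the aryloxide attacks the aryl-bearing allyl terminus, so the branched ether forms with the future C2 centre set (S) by the ligand.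

Step 6
Reactants: 8 4-(benzyloxy)-2-{[(1S)-1-[3,4-bis(benzyloxy)phenyl]prop-2-en-1-yl]oxy}-1-ethenylbenzene
Product: 9 (2S)-7-(benzyloxy)-2-[3,4-bis(benzyloxy)phenyl]-2H-chromene
Conditions: second-generation Grubbs catalyst RuCl2(=CHPh)(PCy3)(H2IMes) (3 mol%), 1,4-benzoquinone (10 mol%), CH2Cl2 (0.01 M), 40 °C
Reagents that add atoms: none
Why: Ring-closing metathesis of a 2-vinylphenyl allyl ether closes ring C as a 2H-chromene under neutral conditions that leave the C2 centre untouched.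

Step 7
Reactants: 9 (2S)-7-(benzyloxy)-2-[3,4-bis(benzyloxy)phenyl]-2H-chromene
Product: 10 (2R,3S,4S)-7-(benzyloxy)-2-[3,4-bis(benzyloxy)phenyl]chromane-3,4-diol (2,3-trans-3,4-cis)
Conditions: OsO4 (2 mol%), NMO (1.5 equiv), acetone/H2O (8:1), rt; aq. Na2SO3
Reagents that add atoms: N-methylmorpholine N-oxide, C[N+]1([O-])CCOCC1; water, O
Why: Upjohn dihydroxylation adds both oxygens syn to C3=C4 on the face opposite the C2 aryl group, so C3 (S) is set from C2.

Step 8
Reactants: 10 (2R,3S,4S)-7-(benzyloxy)-2-[3,4-bis(benzyloxy)phenyl]chromane-3,4-diol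
Product: 11 (2R,3R,4S)-7-(benzyloxy)-2-[3,4-bis(benzyloxy)phenyl]chromane-3,4-diyl diacetate
Conditions: Ac2O, pyridine, DMAP (cat.), CH2Cl2, rt
Reagents that add atoms: acetic anhydride, CC(=O)OC(C)=O
Why: Standard acylation installs the C4 acetate as leaving group and the C3 acetate as participating group for the next step.

Step 9
Reactants: 11 (2R,3R,4S)-7-(benzyloxy)-2-[3,4-bis(benzyloxy)phenyl]chromane-3,4-diyl diacetate; 12 2,4-dihydroxybenzaldehyde
Product: 13 (2R,3S)-2,3-trans-3,4-trans-7-(benzyloxy)-2-[3,4-bis(benzyloxy)phenyl]-4-(5-formyl-2,4-dihydroxyphenyl)chroman-3-yl acetate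
Conditions: 12 (5 equiv), TMSOTf (0.2 equiv), MeCN/CH2Cl2, −30 to 0 °C; aq. NaHCO3
Reagents that add atoms: none
Why: In this Friedel–Crafts C4 arylation of a flavan-4-yl cation the acid ionises the C4 acetate to a cation stabilised by the para 7-benzyloxy group, the C3 acetate bridges or shields the β face, and C5 of 12 (para to its 2-OH, ortho to its 4-OH) attacks from the α face to give the 3,4-trans C4–C6' bond.

Step 10
Reactants: 13 (2R,3S)-2,3-trans-3,4-trans-7-(benzyloxy)-2-[3,4-bis(benzyloxy)phenyl]-4-(5-formyl-2,4-dihydroxyphenyl)chroman-3-yl acetate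
Product: 15 (2R,3S)-2,3-trans-3,4-trans-7-(benzyloxy)-2-[3,4-bis(benzyloxy)phenyl]-4-[2-(benzyloxy)-5-formyl-4-hydroxyphenyl]chroman-3-ol, via 4-O-benzyl acetate 14 (not isolated)
Conditions: BnBr (1.1 equiv), K2CO3 (1.2 equiv), DMF, rt; then MeOH, K2CO3 (2 equiv), rt
Reagents that add atoms: benzyl bromide, BrCc1ccccc1
Why: Williamson benzylation is selective for the hydroxyl para to the formyl group because the ortho hydroxyl is held in a hydrogen bond to the carbonyl, and carbonate-catalysed methanolysis then removes the acetate in the same flask.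

Step 11
Reactants: 15 (2R,3S)-2,3-trans-3,4-trans-7-(benzyloxy)-2-[3,4-bis(benzyloxy)phenyl]-4-[2-(benzyloxy)-5-formyl-4-hydroxyphenyl]chroman-3-ol
Product: 16 (2R,3S)-2,3-trans-3,4-trans-7-(benzyloxy)-2-[3,4-bis(benzyloxy)phenyl]-4-[2-(benzyloxy)-5-ethenyl-4-hydroxyphenyl]chroman-3-ol
Conditions: Ph3PCH3Br (4 equiv), KOt-Bu (4 equiv), THF, 0 °C to rt; aq. NH4Cl
Reagents that add atoms: methyltriphenylphosphonium bromide (CH2 source through its ylide), C[P+](c1ccccc1)(c1ccccc1)c1ccccc1.[Br-]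
Why: Wittig methylenation as in step 4, with enough ylide to cover the phenol, turns the formyl group into the ring D vinyl group without touching any stereocentre.

Step 12
Reactants: 16 (2R,3S)-2,3-trans-3,4-trans-7-(benzyloxy)-2-[3,4-bis(benzyloxy)phenyl]-4-[2-(benzyloxy)-5-ethenyl-4-hydroxyphenyl]chroman-3-ol; 4 (2E)-3-[3,4-bis(benzyloxy)phenyl]prop-2-en-1-yl methyl carbonate
Product: 18 (2R,3S)-2,3-trans-3,4-trans-7-(benzyloxy)-2-[3,4-bis(benzyloxy)phenyl]-4-[2-(benzyloxy)-4-{[(1S)-1-[3,4-bis(benzyloxy)phenyl]prop-2-en-1-yl]oxy}-5-ethenylphenyl]chroman-3-ol, via lithium aryloxide 17 (not isolated)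
Conditions: LiN(SiMe3)2 (1.0 equiv), THF, 0 °C; then 4 (1.5 equiv), [Ir(cod)Cl]2 (4 mol%), (Sa,Sc,Sc)-O,O'-(1,1'-binaphthalene-2,2'-diyl) N,N-bis(1-phenylethyl)phosphoramidite (8 mol%), THF, rt to 40 °C
Reagents that add atoms: none
Why: The same iridium-catalysed branched-selective allylic etherification as in step 5 applies, since one equivalent of base deprotonates only the phenol, the secondary alcohol stays a spectator, and the ligand sets the future C2' centre (S) independently of the remote upper unit.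

Step 13
Reactants: 18 (2R,3S)-2,3-trans-3,4-trans-7-(benzyloxy)-2-[3,4-bis(benzyloxy)phenyl]-4-[2-(benzyloxy)-4-{[(1S)-1-[3,4-bis(benzyloxy)phenyl]prop-2-en-1-yl]oxy}-5-ethenylphenyl]chroman-3-ol
Product: 19 (2R,3S)-2,3-trans-3,4-trans-7-(benzyloxy)-2-[3,4-bis(benzyloxy)phenyl]-4-{(2S)-7-(benzyloxy)-2-[3,4-bis(benzyloxy)phenyl]-2H-chromen-6-yl}chroman-3-ol
Conditions: second-generation Grubbs catalyst RuCl2(=CHPh)(PCy3)(H2IMes) (5 mol%), 1,4-benzoquinone (10 mol%), CH2Cl2 (0.005 M), 40 °C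
Reagents that add atoms: none
Why: The ruthenium benzylidene exchanges onto the monosubstituted alkene of the allyl ether, the new alkylidene adds to the ortho vinyl group in a [2+2] cycloaddition, and cycloreversion of the ruthenacyclobutane expels ethene and forms C3'=C4'. The closest known reaction type is ring-closing metathesis of 2-vinylphenyl allyl ethers to 2H-chromenes. Ring F closes as a six-membered ring by diene ring-closing metathesis between two terminal alkenes held ortho on ring D through O1', so no strain is built up and loss of ethene drives the closure. No stereocentre is created, and the C2' centre from step 12 and the three centres of the upper unit lie outside the reacting atoms and should be carried through unchanged. The step needs ring closure to win over intermolecular metathesis, which the ortho arrangement and high dilution secure, and it needs the doubly activated C2'–O bond and the alkene position to survive, which the neutral medium and the hydride scavenger 1,4-benzoquinone secure. The free C3 hydroxyl and the benzyl ethers are inert to the catalyst.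

Step 14
Reactants: 19 (2R,3S)-2,3-trans-3,4-trans-7-(benzyloxy)-2-[3,4-bis(benzyloxy)phenyl]-4-{(2S)-7-(benzyloxy)-2-[3,4-bis(benzyloxy)phenyl]-2H-chromen-6-yl}chroman-3-ol
Product: 20 (2R,3S)-2,3-trans-3,4-trans-7-(benzyloxy)-2-[3,4-bis(benzyloxy)phenyl]-4-{(2R,3S,4S)-7-(benzyloxy)-2-[3,4-bis(benzyloxy)phenyl]-3,4-dihydroxychroman-6-yl}chroman-3-ol
Conditions: OsO4 (5 mol%), NMO (2 equiv), acetone/H2O (8:1), rt; aq. Na2SO3
Reagents that add atoms: N-methylmorpholine N-oxide, C[N+]1([O-])CCOCC1; water, O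
Why: Upjohn dihydroxylation anti to the C2' aryl sets C3' (S), while the C4' configuration formed here is erased in step 15.

Step 15
Reactants: 20 (2R,3S)-2,3-trans-3,4-trans-7-(benzyloxy)-2-[3,4-bis(benzyloxy)phenyl]-4-{(2R,3S,4S)-7-(benzyloxy)-2-[3,4-bis(benzyloxy)phenyl]-3,4-dihydroxychroman-6-yl}chroman-3-ol
Product: 21 (2R,3R)-7-(benzyloxy)-2-[3,4-bis(benzyloxy)phenyl]-6-{(2R,3S)-2,3-trans-3,4-trans-7-(benzyloxy)-2-[3,4-bis(benzyloxy)phenyl]-3-hydroxychroman-4-yl}-3-hydroxychroman-4-one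
Conditions: activated MnO2 (15 equiv), CH2Cl2, rt
Reagents that add atoms: none
Why: MnO2 is selective for benzylic alcohols, so only the C4' carbinol on the electron-rich ring D should be oxidised, giving the 2',3'-trans dihydroflavonol and leaving the two non-benzylic secondary alcohols.

Step 16
Reactants: 21 (2R,3R)-7-(benzyloxy)-2-[3,4-bis(benzyloxy)phenyl]-6-{(2R,3S)-2,3-trans-3,4-trans-7-(benzyloxy)-2-[3,4-bis(benzyloxy)phenyl]-3-hydroxychroman-4-yl}-3-hydroxychroman-4-one
Product: 22 (2R,3R)-2-(3,4-dihydroxyphenyl)-6-{(2R,3S)-2,3-trans-3,4-trans-2-(3,4-dihydroxyphenyl)-3,7-dihydroxychroman-4-yl}-3,7-dihydroxychroman-4-one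
Conditions: H2 (1 atm), 10% Pd/C, THF/MeOH (1:1), rt
Reagents that add atoms: none
Why: Hydrogenolysis cleaves the six aryl benzyl ethers, while the aryl ketone flanked by ortho and para oxygen donors and the cyclic benzylic C–O and C–C bonds are not reduced in neutral medium, as in routine debenzylation of flavan-3-ols and dihydroflavonols.

Step 17
Reactants: 22 (2R,3R)-2-(3,4-dihydroxyphenyl)-6-{(2R,3S)-2,3-trans-3,4-trans-2-(3,4-dihydroxyphenyl)-3,7-dihydroxychroman-4-yl}-3,7-dihydroxychroman-4-one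
Product: 23 (2R,3S,4R)-2-(3,4-dihydroxyphenyl)-6-{(2R,3S)-2,3-trans-3,4-trans-2-(3,4-dihydroxyphenyl)-3,7-dihydroxychroman-4-yl}chromane-3,4,7-triol (CNP0280090.3)
Conditions: NaBH4 (6 equiv), degassed EtOH, 0 °C; AcOH to pH 6; Sephadex LH-20 (EtOH)
Reagents that add atoms: none
Why: In this borohydride reduction of a 2,3-trans dihydroflavonol, hydride adds axially to C4' on the face cis to the C3' hydroxyl, which should give the all-equatorial 3',4'-trans diol (4'R) as is classical for this compound class, and the work-up is kept near neutral because the product ionises at C4' in acid.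

**Compound list**

1 | 3,4-bis(benzyloxy)benzaldehyde | O=Cc1ccc(OCc2ccccc2)c(OCc2ccccc2)c1 | starting material
2 | ethyl (2E)-3-[3,4-bis(benzyloxy)phenyl]prop-2-enoate | CCOC(=O)/C=C/c1ccc(OCc2ccccc2)c(OCc2ccccc2)c1 | intermediate
3 | (2E)-3-[3,4-bis(benzyloxy)phenyl]prop-2-en-1-ol | OC/C=C/c1ccc(OCc2ccccc2)c(OCc2ccccc2)c1 | intermediate
4 | (2E)-3-[3,4-bis(benzyloxy)phenyl]prop-2-en-1-yl methyl carbonate | COC(=O)OC/C=C/c1ccc(OCc2ccccc2)c(OCc2ccccc2)c1 | intermediate
5 | 4-(benzyloxy)-2-hydroxybenzaldehyde | O=Cc1ccc(OCc2ccccc2)cc1O | starting material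
6 | 5-(benzyloxy)-2-ethenylphenol | C=Cc1ccc(OCc2ccccc2)cc1O | intermediate
7 | lithium 5-(benzyloxy)-2-ethenylphenoxide | [Li+].C=Cc1ccc(OCc2ccccc2)cc1[O-] | intermediate
8 | 4-(benzyloxy)-2-{[(1S)-1-[3,4-bis(benzyloxy)phenyl]prop-2-en-1-yl]oxy}-1-ethenylbenzene | C=Cc1ccc(OCc2ccccc2)cc1O[C@H](c1ccc(OCc2ccccc2)c(OCc2ccccc2)c1)C=C | intermediate
9 | (2S)-7-(benzyloxy)-2-[3,4-bis(benzyloxy)phenyl]-2H-chromene | c1ccccc1COc1ccc2c(c1)O[C@H](c1ccc(OCc3ccccc3)c(OCc3ccccc3)c1)C=C2 | intermediate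
10 | (2R,3S,4S)-7-(benzyloxy)-2-[3,4-bis(benzyloxy)phenyl]chromane-3,4-diol (2,3-trans-3,4-cis) | c1ccccc1COc1ccc2c(c1)O[C@H](c1ccc(OCc3ccccc3)c(OCc3ccccc3)c1)[C@@H](O)[C@H]2O | intermediate
11 | (2R,3R,4S)-7-(benzyloxy)-2-[3,4-bis(benzyloxy)phenyl]chromane-3,4-diyl diacetate | c1ccccc1COc1ccc2c(c1)O[C@H](c1ccc(OCc3ccccc3)c(OCc3ccccc3)c1)[C@@H](OC(C)=O)[C@H]2OC(C)=O | intermediate
12 | 2,4-dihydroxybenzaldehyde | O=Cc1ccc(O)cc1O | starting material
13 | (2R,3S)-2,3-trans-3,4-trans-7-(benzyloxy)-2-[3,4-bis(benzyloxy)phenyl]-4-(5-formyl-2,4-dihydroxyphenyl)chroman-3-yl acetate (C4 aryl α, cis to the C2 aryl) | c1ccccc1COc1ccc2c(c1)O[C@H](c1ccc(OCc3ccccc3)c(OCc3ccccc3)c1)[C@@H](OC(C)=O)[C@@H]2c1cc(C=O)c(O)cc1O | intermediate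
14 | (2R,3S)-2,3-trans-3,4-trans-7-(benzyloxy)-2-[3,4-bis(benzyloxy)phenyl]-4-[2-(benzyloxy)-5-formyl-4-hydroxyphenyl]chroman-3-yl acetate | c1ccccc1COc1ccc2c(c1)O[C@H](c1ccc(OCc3ccccc3)c(OCc3ccccc3)c1)[C@@H](OC(C)=O)[C@@H]2c1cc(C=O)c(O)cc1OCc1ccccc1 | intermediate
15 | (2R,3S)-2,3-trans-3,4-trans-7-(benzyloxy)-2-[3,4-bis(benzyloxy)phenyl]-4-[2-(benzyloxy)-5-formyl-4-hydroxyphenyl]chroman-3-ol | c1ccccc1COc1ccc2c(c1)O[C@H](c1ccc(OCc3ccccc3)c(OCc3ccccc3)c1)[C@@H](O)[C@@H]2c1cc(C=O)c(O)cc1OCc1ccccc1 | intermediate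
16 | (2R,3S)-2,3-trans-3,4-trans-7-(benzyloxy)-2-[3,4-bis(benzyloxy)phenyl]-4-[2-(benzyloxy)-5-ethenyl-4-hydroxyphenyl]chroman-3-ol | c1ccccc1COc1ccc2c(c1)O[C@H](c1ccc(OCc3ccccc3)c(OCc3ccccc3)c1)[C@@H](O)[C@@H]2c1cc(C=C)c(O)cc1OCc1ccccc1 | intermediate
17 | lithium aryloxide of 16 (lithium 5-(benzyloxy)-2-ethenyl-4-[(2R,3S)-2,3-trans-3,4-trans-7-(benzyloxy)-2-[3,4-bis(benzyloxy)phenyl]-3-hydroxychroman-4-yl]phenoxide) | [Li+].c1ccccc1COc1ccc2c(c1)O[C@H](c1ccc(OCc3ccccc3)c(OCc3ccccc3)c1)[C@@H](O)[C@@H]2c1cc(C=C)c([O-])cc1OCc1ccccc1 | intermediate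
18 | (2R,3S)-2,3-trans-3,4-trans-7-(benzyloxy)-2-[3,4-bis(benzyloxy)phenyl]-4-[2-(benzyloxy)-4-{[(1S)-1-[3,4-bis(benzyloxy)phenyl]prop-2-en-1-yl]oxy}-5-ethenylphenyl]chroman-3-ol | c1ccccc1COc1ccc2c(c1)O[C@H](c1ccc(OCc3ccccc3)c(OCc3ccccc3)c1)[C@@H](O)[C@@H]2c1cc(C=C)c(cc1OCc1ccccc1)O[C@H](c1ccc(OCc3ccccc3)c(OCc3ccccc3)c1)C=C | intermediate
19 | (2R,3S)-2,3-trans-3,4-trans-7-(benzyloxy)-2-[3,4-bis(benzyloxy)phenyl]-4-{(2S)-7-(benzyloxy)-2-[3,4-bis(benzyloxy)phenyl]-2H-chromen-6-yl}chroman-3-ol | c1ccccc1COc1ccc2c(c1)O[C@H](c1ccc(OCc3ccccc3)c(OCc3ccccc3)c1)[C@@H](O)[C@@H]2c1cc3c(cc1OCc1ccccc1)O[C@H](c1ccc(OCc4ccccc4)c(OCc4ccccc4)c1)C=C3 | intermediate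
20 | (2R,3S)-2,3-trans-3,4-trans-7-(benzyloxy)-2-[3,4-bis(benzyloxy)phenyl]-4-{(2R,3S,4S)-7-(benzyloxy)-2-[3,4-bis(benzyloxy)phenyl]-3,4-dihydroxychroman-6-yl}chroman-3-ol | c1ccccc1COc1ccc2c(c1)O[C@H](c1ccc(OCc3ccccc3)c(OCc3ccccc3)c1)[C@@H](O)[C@@H]2c1cc3c(cc1OCc1ccccc1)O[C@H](c1ccc(OCc4ccccc4)c(OCc4ccccc4)c1)[C@@H](O)[C@H]3O | intermediate
21 | (2R,3R)-7-(benzyloxy)-2-[3,4-bis(benzyloxy)phenyl]-6-{(2R,3S)-2,3-trans-3,4-trans-7-(benzyloxy)-2-[3,4-bis(benzyloxy)phenyl]-3-hydroxychroman-4-yl}-3-hydroxychroman-4-one | c1ccccc1COc1ccc2c(c1)O[C@H](c1ccc(OCc3ccccc3)c(OCc3ccccc3)c1)[C@@H](O)[C@@H]2c1cc3c(cc1OCc1ccccc1)O[C@H](c1ccc(OCc4ccccc4)c(OCc4ccccc4)c1)[C@@H](O)C3=O | intermediate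
22 | (2R,3R)-2-(3,4-dihydroxyphenyl)-6-{(2R,3S)-2,3-trans-3,4-trans-2-(3,4-dihydroxyphenyl)-3,7-dihydroxychroman-4-yl}-3,7-dihydroxychroman-4-one | Oc1ccc2c(c1)O[C@H](c1ccc(O)c(O)c1)[C@@H](O)[C@@H]2c1cc2c(cc1O)O[C@H](c1ccc(O)c(O)c1)[C@@H](O)C2=O | intermediate
23 | (2R,3S,4R)-2-(3,4-dihydroxyphenyl)-6-{(2R,3S)-2,3-trans-3,4-trans-2-(3,4-dihydroxyphenyl)-3,7-dihydroxychroman-4-yl}chromane-3,4,7-triol (CNP0280090.3) | Oc1ccc2c(c1)O[C@H](c1ccc(O)c(O)c1)[C@@H](O)[C@@H]2c1cc2c(cc1O)O[C@H](c1ccc(O)c(O)c1)[C@@H](O)[C@@H]2O | target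

**Step count and risks**

Total step count: 17. Longest linear sequence: 16 steps (steps 1–3, then 5–17).

Steps most likely to fail:

1. Step 9. The formyl group makes 12 a weak nucleophile, so the C4 cation may instead be captured by ring A of a second molecule of 11 (self-condensation), or by C3 or a phenolic oxygen of 12. Fallback: setting out from 11, the same acid-catalysed arylation is run with resorcinol in large excess, a far stronger nucleophile with a single accessible position, to give (2R,3S)-2,3-trans-3,4-trans-7-(benzyloxy)-2-[3,4-bis(benzyloxy)phenyl]-4-(2,4-dihydroxyphenyl)chroman-3-yl acetate F1. Magnesium-mediated ortho-formylation (MgCl2, Et3N, paraformaldehyde, MeCN, reflux) then places the formyl group on the resorcinol carbon ortho to one hydroxyl and para to the other, the only unhindered ortho site. The sequence comes back to the route at 13.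

2. Step 12. The branched ether carries an electron-rich aryl group and an aryloxide leaving group, so the catalyst may re-ionise it and erode both the branched-to-linear preference and the configuration at the future C2', and the ortho-substituted aryloxide may turn over slowly. The same process in step 5 would lower the enantiomeric purity of the upper unit, which can be raised by crystallisation of diol 10. Fallback: setting out from 16 and from aldehyde 1, addition of CH2=CHMgBr to 1 (THF, 0 °C) gives racemic 1-[3,4-bis(benzyloxy)phenyl]prop-2-en-1-ol F2. Sharpless kinetic resolution (Ti(Oi-Pr)4, diisopropyl tartrate, t-BuOOH, CH2Cl2, −20 °C, tartrate antipode chosen so that the (S)-alcohol is epoxidised) leaves (1R)-1-[3,4-bis(benzyloxy)phenyl]prop-2-en-1-ol F3. Mitsunobu etherification of phenol 16 with F3 (PPh3, DIAD, toluene, 0 °C) proceeds with inversion at the carbinol carbon and comes back to the route at 18.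

3. Step 15. Oxidative cleavage of the cis-glycol between C3' and C4', or further dehydrogenation toward the flavonol, may compete with the selective benzylic oxidation. Fallback: setting out from 19, epoxidation with dimethyldioxirane (acetone/CH2Cl2, −20 °C) anti to the C2' aryl gives the 3',4'-epoxide of 19, F4, which is not isolated. Water opens it in the same flask at benzylic C4' to the hexa-O-benzyl 2',3'-trans-3',4'-trans diol F5, the C4' epimer being removed by chromatography. Short hydrogenolysis (H2, Pd(OH)2/C, EtOAc/MeOH, rt) then removes the benzyl ethers and comes back to the route at 23.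

**Further compounds**

F1 | step 9 | (2R,3S)-2,3-trans-3,4-trans-7-(benzyloxy)-2-[3,4-bis(benzyloxy)phenyl]-4-(2,4-dihydroxyphenyl)chroman-3-yl acetate | c1ccccc1COc1ccc2c(c1)O[C@H](c1ccc(OCc3ccccc3)c(OCc3ccccc3)c1)[C@@H](OC(C)=O)[C@@H]2c1ccc(O)cc1O
F2 | step 12 | racemic 1-[3,4-bis(benzyloxy)phenyl]prop-2-en-1-ol | OC(C=C)c1ccc(OCc2ccccc2)c(OCc2ccccc2)c1
F3 | step 12 | (1R)-1-[3,4-bis(benzyloxy)phenyl]prop-2-en-1-ol | O[C@@H](c1ccc(OCc2ccccc2)c(OCc2ccccc2)c1)C=C
F4 | step 15 | 3',4'-epoxide of 19 with the oxirane oxygen anti to the C2' aryl | c1ccccc1COc1ccc2c(c1)O[C@H](c1ccc(OCc3ccccc3)c(OCc3ccccc3)c1)[C@@H](O)[C@@H]2c1cc3c(cc1OCc1ccccc1)O[C@H](c1ccc(OCc4ccccc4)c(OCc4ccccc4)c1)[C@H]4O[C@H]43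
F5 | step 15 | (2R,3S)-2,3-trans-3,4-trans-7-(benzyloxy)-2-[3,4-bis(benzyloxy)phenyl]-4-{(2R,3S,4R)-7-(benzyloxy)-2-[3,4-bis(benzyloxy)phenyl]-3,4-dihydroxychroman-6-yl}chroman-3-ol | c1ccccc1COc1ccc2c(c1)O[C@H](c1ccc(OCc3ccccc3)c(OCc3ccccc3)c1)[C@@H](O)[C@@H]2c1cc3c(cc1OCc1ccccc1)O[C@H](c1ccc(OCc4ccccc4)c(OCc4ccccc4)c1)[C@@H](O)[C@@H]3O
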